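## Analysis of the target

The target is a germacranolide: a ten-membered carbocycle C1–C10 with C14 as a methyl ester on C10 and C15 as a methyl group on C4. It is trans-fused at C6/C7 to an α-methylene-γ-butyrolactone (O6–C12(=O)–C11(=C13H2)–C7). C10=C1–C2=C3 is a 1,3-diene conjugated with the C14 ester, and both of its double bonds are cis inside the ring (C9 and C2 on one side of C10=C1, C1 and C4 on one side of C2=C3). C4–C5 is a trans epoxide (C3 and C6 on opposite sides), so C2=C3 is part of a vinyl epoxide.

The ring carries six contiguous stereocentres, C4 to C9. O6 is trans to the C7–C11 bond, O8 is cis to it, O9 is trans to O8, and the epoxide oxygen at C5 is threo to O6. Two more stereocentres sit in the C8 ester, a (2S,3R)-2,3-dimethyloxirane-2-carboxylate with the two methyl groups cis.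

The sensitive groups are the α-methylene lactone (a Michael acceptor), two epoxides, a cis,cis-dienoate that can isomerise, and three different esters (acetate, glycidate, methyl ester) that cannot be hydrolysed selectively. Each acyl group therefore has to be put on the correct oxygen directly.

The hard parts are the ten-membered ring, the two cis double bonds in a row, and the C6–C9 tetrad.

The feature that the route uses is this: the cis,cis-diene C10=C1–C2=C3 is flanked by the two sp3 atoms C9 (O-bearing) and C4 (methyl-bearing). One extra bond C4–C9 would turn C9, C10, C1, C2, C3, C4 into a cyclohexa-1,3-diene (ring A) and C4, C5, C6, C7, C8, C9 into a second six-membered ring (ring B). Ring B, with a carbonyl at C9, C15 on C4 and the three-carbon unit C11–C13 on C7, is the skeleton of carvone.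

## Retrosynthetic reasoning

**Epoxide last (23 from 22).** The C4–C5 epoxide is removed first. In the forward direction the C4=C5 alkene of lactone 22 is the only alkene without an acceptor directly attached, and a peracid should attack it from the outer face. Taking the epoxide off also removes the acid- and nucleophile-sensitive vinyl epoxide from every earlier step.

**Lactone, acetate and C9 carbinol (22 from 20, 19, 18, 17).** The lactone is opened to the 6,12-diol 20, which an oxoammonium oxidation should close again. The acetate comes from alcohol 18, and 18 from ketone 17 by 1,2-reduction. The ketone at C9 is wanted because the key step delivers it.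

**C8 ester by inversion (17 from 12 and 15).** The C8–O bond is cut with inversion: the α-ketol 12 has its C8 hydroxyl trans to the C7 side chain, which is what enolate oxidation of a cyclohexenone gives. Displacement of the derived triflate by the carboxylate of acid 15 should set the cis relation and install the complete side chain in one operation.

**Key disconnection (12 from 7 and 8).** In the ten-membered ring of 12 the bonds C3–C4 and C9–C10 are cut and a bond C4–C9 is drawn. This splits the molecule into the cyclohexenone 7 (C4–C9, C15, C11–C13; ten of the fifteen skeletal carbons with C6, C7 and C8 already set) and pyrone 8 (C10, C14, C1, C2, C3 plus one CO2 to be lost). The forward reaction has to join C4 to pyrone C6 and C10 to the C9 carbonyl, lose CO2, break the C4–C9 bond of the resulting bicyclic alkoxide and regenerate C4=C5. The two cis double bonds then come from ring A and need no separate control.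

**Ring B from carvone (7 from 1).** Enone 7 differs from (S)-carvone 1 by three oxygens: at C12 (allylic oxidation of the isopropenyl group), at C8 (α′-hydroxylation of the kinetic enolate) and at C6 (γ-hydroxylation through the linear dienol ether). All three are six-membered-ring reactions with stereocontrol by the C7 substituent.

**Side chain (15 from 13).** Acid 15 is cut back to the epoxy alcohol 14 and to (E)-2-methylbut-2-en-1-ol 13. The cis methyl groups come from the (E)-alkene and the absolute configuration from a Sharpless epoxidation.

## Alternatives that were turned down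

**Alternative 1:** the textbook disconnection, C6–C7, by an intramolecular Nozaki–Hiyama–Kishi (Barbier) allylation of the seco aldehyde A1 with CrCl2 (divalent chromium). This would close the ten-membered ring and the lactone at once. It was turned down for three reasons:
- A1 must carry the cis,cis-dienoate in an open chain, where no ring holds the geometry and isomerisation to the trans isomers is downhill.
- Its aldehyde sits on an epoxide carbon (C5), which makes it prone to epimerisation and to opening.
- The ring closure would have to set C6 and C7 under control of C8 alone, and every alkene of A1 would have to be built separately in a long linear sequence.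

**Alternative 2:** C2=C3 by ring-closing metathesis of A2 (vinyl epoxide plus 2-substituted pentadienoate) with a ruthenium alkylidene (second-generation Grubbs catalyst). It was turned down for three reasons:
- The step must form a cis alkene that is part of a conjugated diene inside a strained ten-membered ring.
- The alkylidene can engage the internal C10=C1 bond of the dienoate instead, which cuts out C2 and gives a smaller ring.
- All eight stereocentres would have to be in place on a flexible precursor, so the key step simplifies nothing.

**Alternative 3:** the same ring-A idea from an arene: dearomatising ortho-alkylation of methyl 3-methylsalicylate to dienone A3, then addition of a C8 nucleophile to the C9 carbonyl and fragmentation of the C4–C9 bond. The arene would supply nine carbons and the cis,cis-diene. It was turned down for three reasons: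
- The alkylation must create a quaternary C4 bearing a carbon at the aldehyde oxidation level (C5 with a leaving group). That is only available through a reversible aldol-type addition, which rearomatisation undoes.
- C4 competes with the ester-bearing C10 and with the free para position.
- The C8 nucleophile must carry its own oxygen, which leaves only reductive (pinacol-type) closures. Those would reduce the dienone first and expel the C4 substituent.

Key step: step 6

Remark: the C8 ester is read from the SMILES as (2S,3R)-2,3-dimethyloxirane-2-carboxylate (epoxide of tiglic acid, methyl groups cis). Germacrane numbering C1–C15 of the target is used for all intermediates, including the six-membered ones.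

## Route

Step 1
Reactants: 1 (S)-(+)-carvone
Product: 2 (5S)-5-(3-hydroxyprop-1-en-2-yl)-2-methylcyclohex-2-en-1-one (C12 alcohol)
Conditions: SeO2 (cat.), t-BuOOH, salicylic acid (cat.), CH2Cl2, 23 °C
Reagents that add atoms: tert-butyl hydroperoxide, CC(C)(C)OO
Why: SeO2-catalysed allylic hydroxylation (Riley-type ene reaction, then [2,3]-shift) should attack the electron-rich isopropenyl alkene and not the acceptor-substituted ring alkene, so the methyl group C12 becomes CH2OH, the later lactone carbonyl; C7 is not touched.

Step 2
Reactants: 2 C12 alcohol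
Product: 3 C12 tert-butyldimethylsilyl ether of 2
Conditions: t-BuMe2SiCl, imidazole, DMF, 23 °C
Reagents that add atoms: tert-butyldimethylsilyl chloride, CC(C)(C)[Si](C)(C)Cl
Why: Standard silylation of a primary allylic alcohol; the ether should survive amide bases, silyl triflates and the aluminium reagent of step 6.

Step 3
Reactants: 3 silyl ether
Product: 4 α′-silyloxy enone (Me3SiO at C8 trans to the C7 side chain)
Conditions: LiN(iPr)2, THF, −78 °C; 2-(phenylsulfonyl)-3-phenyloxaziridine, −78 °C; Me3SiCl, −78 → 0 °C
Reagents that add atoms: 2-(phenylsulfonyl)-3-phenyloxaziridine, O=S(=O)(c1ccccc1)N1OC1c1ccccc1; chlorotrimethylsilane, C[Si](C)(C)Cl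
Why: Kinetic deprotonation at C8 gives the cross-conjugated enolate, which the N-sulfonyloxaziridine should hydroxylate on the face away from the C7 side chain (C8–O trans to that chain); silylation of the lithium alkoxide in the same flask protects the ketol and leaves C8 too hindered to be enolised in step 4.

Step 4
Reactants: 4 α′-silyloxy enone
Product: 6 γ-hydroxy enone (C6–OH trans to the C7 side chain; C8–OSiMe3 kept), via dienol silyl ether 5 (not isolated)
Conditions: Me3SiOTf, Et3N, CH2Cl2, 0 → 23 °C; then dimethyldioxirane, acetone, −78 °C; pH 7 buffer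
Reagents that add atoms: dimethyldioxirane, CC1(C)OO1
Why: With C8 blocked, soft enolisation should remove a γ-proton at C6 and give the linear dienol ether 5; the dioxirane then oxidises its distal C5=C6 bond on the face away from the C7 side chain and the adduct collapses to the γ-hydroxy enone (vinylogous Rubottom oxidation, the reaction type of the 6-hydroxylation of steroidal 3,5-dienol ethers). This sets C6–O trans to the C7 chain, as the lactone needs.

Step 5
Reactants: 6 γ-hydroxy enone
Product: 7 ring B enone (6-OSiMe2t-Bu; 8-OSiMe3; 12-OSiMe2t-Bu)
Conditions: t-BuMe2SiOTf, 2,6-lutidine, CH2Cl2, −78 °C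
Reagents that add atoms: tert-butyldimethylsilyl triflate, CC(C)(C)[Si](C)(C)OS(=O)(=O)C(F)(F)F
Why: Silylation of the hindered secondary alcohol at low temperature; the labile Me3Si ether at C8 is kept so that the acidic work-up of step 6 frees only that hydroxyl.

Step 6
Reactants: 7 ring B enone; 8 methyl 2-oxo-2H-pyran-3-carboxylate
Product: 12 ten-membered α-ketol (methyl 8-hydroxy-9-oxo-6,12-bis(tert-butyldimethylsilyloxy)germacra-1(10),2,4,11(13)-tetraen-14-oate; C10=C1 and C2=C3 cis in the ring; C4=C5 trans), via aluminium enolate 9 (not isolated), via bridged lactone alkoxide 10 (not isolated), via bicyclic dienyl alkoxide 11 (not isolated)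
Conditions: Et2AlI (1.2 eq), CH2Cl2, −78 °C; 8, −78 → 40 °C; then 1 M HCl, THF, 0 °C
Reagents that add atoms: none
Why: Proposed new method: (1) Et2AlI should deliver iodide to C5 of enone 7 and so give the aluminium enolate 9 at C4 and nowhere else, the known first stage of iodoaluminium Baylis–Hillman-type couplings. (2) C4 adds to C6 of the aluminium-chelated pyrone 8 (Michael addition) and the resulting pyranolate carbon C10 closes onto the C9 ketone (6-exo-trig aldol), a formal inverse-electron-demand [4+2] that builds ring A (C9, C10, C1, C2, C3, C4) as the bridged lactone 10; the closest known reactions are the carbanion-induced ring transformations of 2-pyranones by ketone enolates and the Diels–Alder reactions of 3-carbomethoxy-2-pyrones with enol ethers. (3) Retro-[4+2] loss of CO2 gives the cyclohexadienyl alkoxide 11, which in the known reactions dehydrates to an arene but cannot do so here because C4 is quaternary. (4) Instead the C9 alkoxide breaks the shared C4–C9 bond (oxyanion-driven retro-aldol, equally a 6π disrotatory opening of the cyclohexadiene, closest known type the Grob fragmentation of bicyclic alkoxides); no ring is closed in this event, the bicyclo[4.4.0] system is expanded by four carbons to the ten-membered ring. (5) The resulting trienolate, a vinylogous β-keto ester anion and far more stable than the alkoxide, expels iodide from C5 (E1cB) to give C4=C5. The stereocentres made on the way (C3, C4, C5, C9, C10) are all destroyed again, so every diastereomer of 9–11 should converge on 12, while C6, C7 and C8 come unchanged from 7. C10=C1 and C2=C3 are cis because both were cis bonds of six-membered ring A, and C4=C5 should form trans because the anti elimination from the first-formed conformer places C6 away from C3. The step needs C4 (not C8) as the nucleophile, secured by the conjugate addition of iodide, and attack at pyrone C6 rather than at a carbonyl, secured by the chelated vinylogous acceptor.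

Step 7
Reactants: 13 (E)-2-methylbut-2-en-1-ol
Product: 14 [(2R,3R)-2,3-dimethyloxiran-2-yl]methanol
Conditions: Ti(OiPr)4 (cat.), D-(−)-diethyl tartrate (cat.), t-BuOOH, 4 Å MS, CH2Cl2, −20 °C
Reagents that add atoms: tert-butyl hydroperoxide, CC(C)(C)OO
Why: Sharpless asymmetric epoxidation; for this (E)-allylic alcohol the D-(−)-tartrate should deliver oxygen to the face that gives the (2R,3R)-epoxy alcohol, and the cis relation of the two methyl groups follows from the (E)-alkene.

Step 8
Reactants: 14 epoxy alcohol
Product: 15 (2S,3R)-2,3-dimethyloxirane-2-carboxylic acid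
Conditions: RuCl3 (cat.), NaIO4, MeCN/CCl4/H2O, 0 → 23 °C
Reagents that add atoms: water, O
Why: RuO4 made in the flask oxidises the primary alcohol through the aldehyde hydrate to the acid without opening the trisubstituted epoxide; the geometry at C2 is kept (the descriptor changes from R to S only because the priorities change).

Step 9
Reactants: 12 ten-membered α-ketol; 15 epoxy acid
Product: 17 C8 ester with C8–O cis to the C7 side chain (9-ketone), via triflate 16 (not isolated)
Conditions: Tf2O, 2,6-lutidine, CH2Cl2, −78 °C; then 15, Cs2CO3, 18-crown-6, DMF, −40 → 0 °C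
Reagents that add atoms: none
Why: The only free hydroxyl (C8) is triflated and the α-keto triflate is displaced by the cesium carboxylate in an SN2 reaction that the adjacent carbonyl accelerates. Inversion turns the trans ketol into the cis ester, and the sensitive epoxy acid is introduced once and directly, so no ester has to be told apart from another later.

Step 10
Reactants: 17 keto ester
Product: 18 C9 alcohol (C9–O trans to C8–O)
Conditions: NaBH4, CeCl3·7H2O, MeOH/THF, −78 °C; AcOH quench
Reagents that add atoms: none
Why: Luche reduction: CeCl3 directs hydride to the carbonyl carbon of the doubly activated enone (1,2-addition), and attack anti to the C8–O bond (polar Felkin–Anh model) should give the 8,9-threo alcohol.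

Step 11
Reactants: 18 C9 alcohol
Product: 19 C9 acetate
Conditions: Ac2O, DMAP (cat.), pyridine, CH2Cl2, 0 °C
Reagents that add atoms: acetic anhydride, CC(=O)OC(C)=O
Why: Acylation of the allylic secondary alcohol under nucleophilic catalysis, carried out at once so that the C8 acyl group cannot migrate to O9.

Step 12
Reactants: 19 bis-silyl ether
Product: 20 6,12-diol
Conditions: HF·pyridine, pyridine, THF, 0 → 23 °C
Reagents that add atoms: none
Why: Fluoride cleaves both tert-butyldimethylsilyl ethers; the buffered, slightly acidic medium should avoid acyl migration and conjugate addition to the dienoate and should leave the glycidic ester intact.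

Step 13
Reactants: 20 6,12-diol
Product: 22 trans-fused α-methylene-γ-butyrolactone with C4=C5 alkene, via lactol 21 (not isolated)
Conditions: TEMPO (cat.), PhI(OAc)2, CH2Cl2, 23 °C
Reagents that add atoms: none
Why: Oxoammonium oxidation is selective for the primary allylic alcohol; the enal is trapped by the C6 hydroxyl as lactol 21, which is oxidised on to the lactone. The trans ring fusion is fixed by C6 and C7.

Step 14
Reactants: 22 lactone
Product: 23 target CNP0229507.7
Conditions: mCPBA, NaHCO3, CH2Cl2, 0 °C
Reagents that add atoms: 3-chloroperbenzoic acid, OOC(=O)c1cccc(Cl)c1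
Why: Prilezhaev epoxidation: C4=C5 is the only alkene without an acceptor directly attached. The peracid should approach from the outer face of the ring with H6 in the alkene plane (allylic strain with C15), which places the oxygen syn to O6 and gives the trans 4,5-epoxide with the C5/C6 relation of the target.

## Compound list

1 | (S)-(+)-carvone, (5S)-2-methyl-5-(prop-1-en-2-yl)cyclohex-2-en-1-one | CC1=CC[C@H](C(C)=C)CC1=O | starting material
2 | (5S)-5-(3-hydroxyprop-1-en-2-yl)-2-methylcyclohex-2-en-1-one | CC1=CC[C@H](C(=C)CO)CC1=O | intermediate
3 | C12 tert-butyldimethylsilyl ether of 2 | CC1=CC[C@H](C(=C)CO[Si](C)(C)C(C)(C)C)CC1=O | intermediate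
4 | 3 with a trimethylsilyloxy group at C8, trans to the C7 side chain | CC1=CC[C@H](C(=C)CO[Si](C)(C)C(C)(C)C)[C@@H](O[Si](C)(C)C)C1=O | intermediate
5 | linear dienol trimethylsilyl ether of 4 (C9=C4, C5=C6) | CC1=C(O[Si](C)(C)C)[C@H](O[Si](C)(C)C)[C@@H](C(=C)CO[Si](C)(C)C(C)(C)C)C=C1 | intermediate (not isolated)
6 | γ-hydroxy enone: C6–OH trans to the C7 side chain, C8–OSiMe3 | CC1=C[C@@H](O)[C@H](C(=C)CO[Si](C)(C)C(C)(C)C)[C@@H](O[Si](C)(C)C)C1=O | intermediate
7 | ring B enone: 6-O-TBS, 8-O-TMS, 12-O-TBS | CC1=C[C@@H](O[Si](C)(C)C(C)(C)C)[C@H](C(=C)CO[Si](C)(C)C(C)(C)C)[C@@H](O[Si](C)(C)C)C1=O | intermediate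
8 | methyl 2-oxo-2H-pyran-3-carboxylate | COC(=O)C1=CC=COC1=O | starting material
9 | diethylaluminium enolate (C9=C4) with iodine at C5 | CC1=C(O[Al](CC)CC)[C@H](O[Si](C)(C)C)[C@@H](C(=C)CO[Si](C)(C)C(C)(C)C)[C@H](O[Si](C)(C)C(C)(C)C)[C@H]1I | intermediate (not isolated)
10 | bridged lactone (2-oxabicyclo[2.2.2]octenone on ring B), aluminium alkoxide at C9; mixture at C3, C4, C9, C10 | COC(=O)C12C=CC(OC1=O)C1(C)[C@H](I)[C@@H](O[Si](C)(C)C(C)(C)C)[C@H](C(=C)CO[Si](C)(C)C(C)(C)C)[C@@H](O[Si](C)(C)C)C21O[Al](CC)CC | intermediate (not isolated)
11 | bicyclo[4.4.0]deca-2,4-diene ester (ring A diene), aluminium alkoxide at C9; mixture at C4, C9 | COC(=O)C1=CC=CC2(C)[C@H](I)[C@@H](O[Si](C)(C)C(C)(C)C)[C@H](C(=C)CO[Si](C)(C)C(C)(C)C)[C@@H](O[Si](C)(C)C)C12O[Al](CC)CC | intermediate (not isolated)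
12 | methyl 8-hydroxy-9-oxo-6,12-bis(tert-butyldimethylsilyloxy)germacra-1(10),2,4,11(13)-tetraen-14-oate; C8–OH trans to the C7 side chain | O=C1[C@H](O)[C@@H](C(=C)CO[Si](C)(C)C(C)(C)C)[C@H](O[Si](C)(C)C(C)(C)C)/C=C(C)/C=C\C=C/1C(=O)OC | intermediate
13 | (E)-2-methylbut-2-en-1-ol | C/C=C(\C)CO | starting material
14 | [(2R,3R)-2,3-dimethyloxiran-2-yl]methanol | OC[C@@]1(C)O[C@@H]1C | intermediate
15 | (2S,3R)-2,3-dimethyloxirane-2-carboxylic acid | OC(=O)[C@@]1(C)O[C@@H]1C | intermediate
16 | C8 triflate of 12 | O=C1[C@H](OS(=O)(=O)C(F)(F)F)[C@@H](C(=C)CO[Si](C)(C)C(C)(C)C)[C@H](O[Si](C)(C)C(C)(C)C)/C=C(C)/C=C\C=C/1C(=O)OC | intermediate (not isolated)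
17 | 9-ketone with the (2S,3R)-epoxy ester at C8, C8–O cis to the C7 side chain | O=C1[C@@H](OC(=O)[C@@]2(C)O[C@@H]2C)[C@@H](C(=C)CO[Si](C)(C)C(C)(C)C)[C@H](O[Si](C)(C)C(C)(C)C)/C=C(C)/C=C\C=C/1C(=O)OC | intermediate
18 | C9 alcohol, C9–O trans to C8–O | O[C@@H]1[C@@H](OC(=O)[C@@]2(C)O[C@@H]2C)[C@@H](C(=C)CO[Si](C)(C)C(C)(C)C)[C@H](O[Si](C)(C)C(C)(C)C)/C=C(C)/C=C\C=C/1C(=O)OC | intermediate
19 | C9 acetate | CC(=O)O[C@@H]1[C@@H](OC(=O)[C@@]2(C)O[C@@H]2C)[C@@H](C(=C)CO[Si](C)(C)C(C)(C)C)[C@H](O[Si](C)(C)C(C)(C)C)/C=C(C)/C=C\C=C/1C(=O)OC | intermediate
20 | 6,12-diol | CC(=O)O[C@@H]1[C@@H](OC(=O)[C@@]2(C)O[C@@H]2C)[C@@H](C(=C)CO)[C@H](O)/C=C(C)/C=C\C=C/1C(=O)OC | intermediate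
21 | 6,12-lactol | C=C1C(O)O[C@H]2[C@H]1[C@H](OC(=O)[C@@]1(C)O[C@@H]1C)[C@@H](OC(C)=O)/C(C(=O)OC)=C\C=C/C(C)=C/2 | intermediate (not isolated)
22 | 6,12-lactone with C4=C5 alkene (4,5-deoxy target) | C=C1C(=O)O[C@H]2[C@H]1[C@H](OC(=O)[C@@]1(C)O[C@@H]1C)[C@@H](OC(C)=O)/C(C(=O)OC)=C\C=C/C(C)=C/2 | intermediate
23 | CNP0229507.7 | C=C1C(=O)O[C@H]2[C@H]1[C@H](OC(=O)[C@@]1(C)O[C@@H]1C)[C@@H](OC(C)=O)/C(C(=O)OC)=C\C=C/[C@@]1(C)O[C@H]21 | target

## Step count and least certain steps

Total: 14 steps. Longest linear sequence: 12 steps (steps 1–6 and 9–14); steps 7–8 make the side-chain acid.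

**Step 6 (key step, proposed new method).** The most likely failure is a stall after the Michael addition: the chelated pyranolate may be too stabilised to close onto the hindered C9 ketone, or the pyranyl ring may open to a dienoic acid before CO2 is lost. A second danger is thermal re-closure of the product (6π closure of the C10=C1–C2=C3–C4=C5 triene across C5/C10, or oxa-6π closure of the cis-dienone), so 12 and its successors are kept cold and carried on at once.

The fallback separates the events into known reactions, sets out from 7 and returns at 12. Me3SiI adds 1,4 to 7 at −78 °C to give the β-iodo silyl enol ether F1. F1 and 8 are combined in an inverse-electron-demand Diels–Alder reaction (neat or under pressure, Yb(fod)3 if needed) to give the isolable bridged lactone F2. Heating F2 in toluene extrudes CO2 and gives the bicyclic dienyl silyl ether F3. Bu4NF in THF at −78 °C then frees the C9 alkoxide, which fragments and loses iodide to give 12.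

**Step 4.** Loss of regiocontrol in the enolisation (removal of the C8 proton instead of a C6 proton) or attack of the oxidant at C4 would give the wrong hydroxy ketone. The fallback sets out from 3 and returns at 7 with the order of the two oxygenations reversed. Isopropenyl acetate with TsOH gives the thermodynamic linear dienol acetate F4. mCPBA converts F4 to the γ-hydroxy enone F5. Silylation gives the silyl ether F6, whose kinetic enolate (LiN(iPr)2) is hydroxylated at C8 with the oxaziridine and silylated with Me3SiCl to give 7.

**Step 9.** Slow displacement (the carboxylate must enter on the side of the C7 chain), with elimination or epimerisation at C8 taking over. The fallback sets out from 12 and returns at 17. Triflate 16 is treated with Bu4N+ NO2− (Lattrell–Dax inversion); hydrolysis of the nitrite ester gives the inverted ketol F7. F7 is then esterified with 15 under Yamaguchi conditions (2,4,6-trichlorobenzoyl chloride, Et3N, DMAP) with retention.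

**Step 10.** Poor facial selectivity if the conformation of the ten-membered ring overrides the Felkin–Anh preference, and migration of the C8 acyl group to O9 in the alkoxide. The fallback sets out from 17 and returns at 19. Chelation-controlled reduction with Zn(BH4)2 is aimed at the 9-epimeric alcohol F8, and a Mitsunobu reaction of F8 with acetic acid (PPh3, DIAD) inverts C9 and gives acetate 19 directly.

**Step 14.** Attack of the peracid on the inner face would give the epimeric epoxide. The fallback sets out from 22 and returns at 23. NBS in aqueous THF gives the bromohydrin F9 (Br at C5, OH at C4, formed by anti addition), and K2CO3 closes it to the epoxide. This sequence puts the oxygen on the face opposite to the one a peracid attacks.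

Further compounds

F1 | step 6 | β-iodo trimethylsilyl enol ether of 7 | CC1=C(O[Si](C)(C)C)[C@H](O[Si](C)(C)C)[C@@H](C(=C)CO[Si](C)(C)C(C)(C)C)[C@H](O[Si](C)(C)C(C)(C)C)[C@H]1I
F2 | step 6 | bridged lactone, C9 trimethylsilyl ether | COC(=O)C12C=CC(OC1=O)C1(C)[C@H](I)[C@@H](O[Si](C)(C)C(C)(C)C)[C@H](C(=C)CO[Si](C)(C)C(C)(C)C)[C@@H](O[Si](C)(C)C)C21O[Si](C)(C)C
F3 | step 6 | bicyclic dienyl ester, C9 trimethylsilyl ether | COC(=O)C1=CC=CC2(C)[C@H](I)[C@@H](O[Si](C)(C)C(C)(C)C)[C@H](C(=C)CO[Si](C)(C)C(C)(C)C)[C@@H](O[Si](C)(C)C)C12O[Si](C)(C)C
F4 | step 4 | linear dienol acetate of 3 | CC1=C(OC(C)=O)C[C@@H](C(=C)CO[Si](C)(C)C(C)(C)C)C=C1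
F5 | step 4 | γ-hydroxy enone without C8 oxygen | CC1=C[C@@H](O)[C@H](C(=C)CO[Si](C)(C)C(C)(C)C)CC1=O
F6 | step 4 | C6 tert-butyldimethylsilyl ether of F5 | CC1=C[C@@H](O[Si](C)(C)C(C)(C)C)[C@H](C(=C)CO[Si](C)(C)C(C)(C)C)CC1=O
F7 | step 9 | C8 epimer of ketol 12 (C8–OH cis to the C7 side chain) | O=C1[C@@H](O)[C@@H](C(=C)CO[Si](C)(C)C(C)(C)C)[C@H](O[Si](C)(C)C(C)(C)C)/C=C(C)/C=C\C=C/1C(=O)OC
F8 | step 10 | C9 epimer of alcohol 18 | O[C@H]1[C@@H](OC(=O)[C@@]2(C)O[C@@H]2C)[C@@H](C(=C)CO[Si](C)(C)C(C)(C)C)[C@H](O[Si](C)(C)C(C)(C)C)/C=C(C)/C=C\C=C/1C(=O)OC
F9 | step 14 | 5-bromo-4-hydroxy bromohydrin of 22 | C=C1C(=O)O[C@H]2[C@H]1[C@H](OC(=O)[C@@]1(C)O[C@@H]1C)[C@@H](OC(C)=O)/C(C(=O)OC)=C\C=C/[C@@](C)(O)[C@H]2Br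
A1 | alternative 1 | seco epoxy aldehyde with 2-(bromomethyl)enoate | O=C[C@H]1O[C@]1(C)/C=C\C=C(C(=O)OC)/[C@H](OC(C)=O)[C@@H](OC(=O)[C@@]1(C)O[C@@H]1C)/C=C(\CBr)C(=O)OC
A2 | alternative 2 | metathesis precursor: lactone with vinyl epoxide and pentadienoate | C=C1C(=O)O[C@H]([C@H]2O[C@]2(C)C=C)[C@H]1[C@H](OC(=O)[C@@]1(C)O[C@@H]1C)[C@@H](OC(C)=O)/C(C(=O)OC)=C\C=C
A3 | alternative 3 | 6-alkyl-6-methylcyclohexa-2,4-dienone from methyl 3-methylsalicylate | COC(=O)C1=CC=CC(C)([C@@H]2O[C@H]2[C@H](C(=C)C(=O)OC)C=O)C1=O
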